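(Readings and results come from a simulation for an exercise; the scatter is artificial.)

Two questions stand on this flask: when it holds most target, and how much.

| setting | Monday's | flask |
|---|---|---|
| substrate | 28 mM | 28 mM |
| reagent in the second phase | 2.5 equiv | 2.50 equiv |
| protic impurity | 0.28 mM | 0.560 mM |
| remark | run made earlier |  |
| time |  | 8.0 d |
| volume of the second phase over the first |  | 1.0 |

Monday's run (percent of the substrate charged)

| time / h | target / % | substrate / % |
|---|---|---|
| 1.33 | 33.1 | 36.4 |
| 4.00 | 63.7 | 3.5 |
| 6.00 | 73.8 | 2.2 |
| 10.0 | 82.9 | 1.1 |
| 15.0 | 86.8 | 0 |
| 20.0 | 87.9 | 0.4 |

(standard deviation of a reading: 0.5 percentage points)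

* time, not beyond 8.0 d, at which the flask holds most target
* the amount of target, in percent of the substrate charged, at that time

- a species is counted by the substrate in it: one idle adduct counts as two
- amounts and yields of target count product in the second phase and idle adduct too
- in the second phase: reagent in the second phase, product in the second phase; everything else is in the first
- charges count per volume of the first phase; a concentration in a rate is the amount of a species over the volume of its own phase; every rate counts per litre of the first phase
- candidate steps: reagent in the reaction phase <-> reagent in the second phase; substrate + reagent in the reaction phase -> target; target <-> product in the second phase; target -> decomposed product; reagent in the reaction phase + protic impurity -> quenched reagent; substrate + target <-> idle adduct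
- the earlier runs hold the two phases in the same ratio of volumes as the flask asked about
- in an amount of target, one idle adduct counts as one target
- no earlier run changes the charge of protic impurity; that part of a forecast is a guess

We bracket one number, the loss constant k: the fraction of counted target T that becomes decomposed product Q per hour. From dQ/dt = kT, integration gives Q = k∫T dt, and Monday's readings give, by trapezoids up to 20.0 h:

∫T dt = 14.6 h

The unread part U = 100 % − T − substrate holds Q plus the substrate share of idle adduct, so Q is at most U. That bounds k from above:

k ≤ U/∫T dt = 0.00800 h⁻¹

We take the adduct as following substrate × target. It is at most U at 10.0 h, which caps it at 6.17 % at 20.0 h, though that substrate reading sits near the scatter. This bounds k from below: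

k ≥ 0.00378 h⁻¹

T rose 3.9 percentage points, then 1.1 points, over the last two intervals. Each rise is feed minus loss, and the loss per interval is at least 1.7 points. If the feed shrinks in a steady ratio, the peak lies between the 15.0 h reading and 0.880 d. Its height lies between 87.9 %, give or take 0.5 points, and 88.3 %. Past the peak we take T to fall as exp(−kt), so we reckon 22.2 % to 45.9 % at 8.0 d. The impurity in this flask is 0.800 % of the reagent charged, and we guess that it moves neither answer much.

The forecast, “Target peaks when adduct release equals decomposition”, gives 1.1 d, later than our bound, and 88.5 %, against our upper limit of 88.3 %.

The flask gives 0.732 d, earlier than our late bound, and 87.7 %.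

    reagent in the reaction phase ⇌ reagent in the second phase, rate k1*([reagent in the reaction phase] - [reagent in the second phase]/K1) per volume of the first phase (partition coefficient = 1.10, kL = 0.00330 min⁻¹)
    substrate + reagent in the reaction phase → target (k = 2.10 L mol⁻¹ min⁻¹)
    target ⇌ product in the second phase, rate k3*([target] - [product in the second phase]/K3) per volume of the first phase (partition coefficient = 1.10, kL = 0.00360 min⁻¹)
    target → decomposed product (k = 2.50 × 10⁻⁴ min⁻¹)
    reagent in the reaction phase + protic impurity → quenched reagent (k = 0.530 L mol⁻¹ min⁻¹)
    substrate + target ⇌ idle adduct, settled at all times (K = 1200 L mol⁻¹)

In the flask at 0.800 d, the step making target has 97 % of its turnover up to 8.0 d behind it, against 13 % for decomposition. Half of the decomposition's turnover up to 8.0 d comes by 2.91 d, and at 8.0 d the flask holds 27.0 % target, between 22.2 % and 45.9 %. Read at 50 h, the same flask is reckoned by our two values of k, from its peak, at 67.7 % to 77.6 % target, and it holds 73.0 %.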